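Compound numbers are those of the compound list after the steps.

## Analysis of the target

The target 15 (C20H14O8) is made of two 2H-chromen-2-one (coumarin) units joined by one ether oxygen, which links C3 of the unprimed unit to C7' of the primed unit. The unprimed unit carries a methoxy group at C6 and a free hydroxyl at C7; the primed unit is a 6'-methoxycoumarin-7'-yl group, that is, scopoletin 8 bound through its phenolic oxygen. There is no stereocentre, and the two ring alkenes C3=C4 and C3'=C4' are held cis by their rings. The sensitive groups are the two lactones (opened by hydroxide or alkoxide, and electrophilic at C4 and C4'), the oxidisable guaiacol-type phenol, and the C3–O–aryl enol ether. The difficulty is the ether: C3 of a finished coumarin is a poor site for O-arylation, and the two halves have nearly the same substitution, so a late union of two coumarins would be hard to direct. The ether is therefore better made on an open-chain carbon, with the unprimed pyranone closed around it afterwards. The strategy rests on the unprimed C3=C4 alkene: it is trisubstituted and endocyclic, bonded at C4 to the benzene carbon C4a and at C3 to the ester carbon C2 and the ether oxygen. Cutting it leaves a vinyl group on C4a and a 2-aryloxyacrylate on the C8a oxygen, two terminal alkenes that metathesis can rejoin.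

## Retrosynthetic reasoning

15 to 14. The O–Si bond at O7 is cut last. The 7-hydroxyl must be masked throughout, because the route acylates the other phenol of the same benzene ring and only one free hydroxyl may be present then. A triisopropylsilyl ether withstands the ylide, the carbodiimide coupling and the ruthenium catalyst, and comes off under buffered fluoride conditions that leave both lactones closed.

14 to 13. The C3=C4 double bond is cut. It is the only carbon–carbon bond of the unprimed pyranone that is not part of the benzene ring, and cutting it leaves the C3–O ether and the O1–C2 ester to be made by ordinary heteroatom chemistry on open-chain pieces. The forward reaction has to join a styrene CH2 terminus and an acrylate CH2 terminus held ortho on one arene, and it must leave the C3'=C4' alkene of the primed unit alone.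

13 to 5 and 12. The O1–C2 ester bond is cut, which divides the molecule into two halves of similar size: the vinylphenol 5 and the acrylic acid 12. The forward reaction is a phenol acylation under neutral carbodiimide activation, so neither the silyl ether nor the lactone is put at risk.

5 to 2 to 1. The vinyl group of 5 comes from the formyl group of 2 by methylenation with the ylide 4, made in the flask from 3. Aldehyde 2 comes from 1 by silylation at O4 only. The selectivity is built into 1: the O2 hydroxyl is tied up in a hydrogen bond to the formyl oxygen, and the O4 hydroxyl, para to the formyl group, is the more acidic and more accessible one.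

12 to 11 to 9 and 10. The acid is unmasked from a tert-butyl ester by anhydrous acid, so no aqueous base comes near the lactone. The methylene C=C bond of 11 is cut to the phosphonate 9 and formaldehyde 10, a Horner–Wadsworth–Emmons olefination.

9 to 7 and 8, and 7 to 6. The ether bond between O7' of scopoletin 8 and the phosphonate-bearing carbon is cut. In the forward sense a rhodium carbenoid from the diazo compound 7 inserts into the O–H bond of 8. This needs no base, whereas alkylation of the phenoxide with an alpha-halophosphonoacetate would suffer attack at halogen. The diazo compound 7 comes from the commercial phosphonoacetate 6 by diazo transfer.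

## Alternatives that were turned down

Alternative 1: The unprimed benzene ring is taken apart instead of the pyranone. The bonds cut are C5–C6, C4a–C8a, C8–C8a and the lactone bond O1–C2.
- Forward key step: the chromium carbene complex A2, (CO)5Cr=C(OMe)C(OtBu)=CH2, is heated with the terminal alkyne of the enyne ester A3, methyl (E)-2-[(6-methoxy-2-oxochromen-7-yl)oxy]pent-2-en-4-ynoate. Alkyne insertion, insertion of one carbonyl ligand and electrocyclisation (Dötz benzannulation) give a phenol whose new hydroxyl lies next to the acrylate arm and lactonises to the 7-O-tert-butyl ether A1.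
- For it: three carbon–carbon bonds and both unprimed rings form in one operation. The terminal alkyne fixes the regiochemistry, and the C6 methoxy group comes from the carbene. On bonds formed per step it is stronger than the chosen route, and on regiocontrol it is equal.
- Against it: chromium is used in stoichiometric amount. A2 is a fragile alpha-alkoxyvinyl carbene complex. A3 needs a trisubstituted enol ether alkene of defined geometry next to a conjugated alkyne. The tert-butyl ether must then be removed with acid.
- Comparison: the benzene ring that this route builds is available with all four substituents in 1. The chosen route offers a catalytic key step, precursors reached by standard steps from compounds that already hold both benzene rings, and no alkene geometry to set before the ring closure.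

Alternative 2: The primed lactone is the ring made late, by cutting O1'–C8a'.
- Forward key step: the indanone A5, 6-[(7-acetoxy-6-methoxy-2-oxochromen-3-yl)oxy]-5-methoxyindan-1-one, is treated with trifluoroperacetic acid A6. Baeyer–Villiger oxidation with aryl migration expands the five-membered ketone to the 3',4'-dihydro lactone A4; dehydrogenation and removal of the acetate follow.
- For it: the migrating aryl carbon is para to a methoxy group, so the regiochemistry of oxygen insertion is dependable, and no stereocentre arises. On these two points it equals the chosen route.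
- Against it: A5 already contains the C3–O ether on a finished unprimed coumarin, so the main problem of the target is only moved. The peroxy acid meets an electron-rich enol ether and two alkoxyarenes, which can be epoxidised or hydroxylated. The ketone is deactivated by the para methoxy group. A 3,4-dihydrocoumarin must afterwards be dehydrogenated under forcing conditions, and an aryl acetate cleaved beside two lactones.
- Comparison: the unit that this route constructs is scopoletin 8, which the chosen route uses intact. The alternative is longer and places its risk in oxidation chemistry on a sensitive substrate.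

Alternative 3: C2 is excised as a one-carbon unit by cutting C2–C3 and C2–O1.
- Forward key step: the phenol A8, 5-(benzyloxy)-4-methoxy-2-[(E)-2-[(6-methoxy-2-oxochromen-7-yl)oxy]ethenyl]phenol, is treated with Pd(OAc)2 A9 and benzoquinone A10 under carbon monoxide A11. Phenol-directed palladation of the C–H bond at the oxygen-bearing alkene carbon, carbonyl insertion and C–O bond formation give the 7-O-benzyl ether A7.
- For it: it is the most atom-economical closure. It needs no phosphonate or acrylate chemistry and is catalytic in palladium. On atom economy and on step count in the scopoletin branch it is stronger than the chosen route.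
- Against it: A8 is a beta-aryloxystyrene whose E geometry must be set. It is an enol ether next to a free phenol, and under divalent palladium or trace acid the phenol can add across it and lead towards benzofurans. Electrophilic palladation of an enol ether prefers the carbon that does not bear oxygen, so five-membered closure may compete. The quinone can oxidise the electron-rich phenol. Hydrogenolysis of the benzyl ether risks saturating C3'=C4'.
- Comparison: the chosen route offers a ring closure whose connectivity is fixed by two terminal CH2 groups, no oxidant in contact with the phenol-derived ring, and a silyl group that is removed without touching either alkene.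

Key step: step 8

Remark on the chemistry: the target has no stereocentre; 9 has one (the phosphonate-bearing carbon), is made and used as the racemate, and loses it in step 5.

## Route

Step 1
Reactants: 1 2,4-dihydroxy-5-methoxybenzaldehyde
Product: 2 2-hydroxy-5-methoxy-4-[tri(propan-2-yl)silyloxy]benzaldehyde
Conditions: iPr3SiCl (1.05 equiv), imidazole, DMF, 0 °C to rt
Reagents that add atoms: chlorotri(propan-2-yl)silane (TIPSCl), CC(C)[Si](Cl)(C(C)C)C(C)C
Why: Imidazole-mediated silylation of a phenol; the O2 hydroxyl is locked in a hydrogen bond to the formyl oxygen, while the O4 hydroxyl, para to the formyl group, is more acidic and more accessible, so the bulky silyl chloride should react at O4 only, as in the usual 4-O-selective protection of 2,4-dihydroxybenzaldehydes.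

Step 2
Reactants: 2 2-hydroxy-5-methoxy-4-[tri(propan-2-yl)silyloxy]benzaldehyde; 3 methyltriphenylphosphonium bromide
Product: 5 2-ethenyl-4-methoxy-5-[tri(propan-2-yl)silyloxy]phenol, via methylidenetriphenylphosphorane 4 (not isolated)
Conditions: 3 (2.5 equiv), KOtBu (2.4 equiv), THF, 0 °C; then 2, 0 °C to rt; aq. NH4Cl
Reagents that add atoms: none
Why: Wittig methylenation; the first equivalent of ylide 4 deprotonates the phenol and further ylide converts the formyl group into the vinyl group through the oxaphosphetane, as known for salicylaldehydes. The silyl ether is meta to the phenoxide and cannot migrate to it, and the slight deficit of KOtBu relative to 3 leaves no free alkoxide to cleave it.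

Step 3
Reactants: 6 tert-butyl 2-(diethoxyphosphoryl)acetate
Product: 7 tert-butyl 2-diazo-2-(diethoxyphosphoryl)acetate
Conditions: NaH, THF, 0 °C; then 4-AcNHC6H4SO2N3, 0 °C to rt; aq. NH4Cl
Reagents that add atoms: 4-acetamidobenzenesulfonyl azide, CC(=O)Nc1ccc(cc1)S(=O)(=O)N=[N+]=[N-]
Why: Regitz diazo transfer; the sodium phosphonoacetate carbanion attacks the terminal nitrogen of the sulfonyl azide and the adduct fragments to the diazo compound and the sulfonamide anion.

Step 4
Reactants: 7 tert-butyl 2-diazo-2-(diethoxyphosphoryl)acetate; 8 scopoletin (7-hydroxy-6-methoxy-2H-chromen-2-one)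
Product: 9 tert-butyl 2-(diethoxyphosphoryl)-2-[(6-methoxy-2-oxo-2H-chromen-7-yl)oxy]acetate (racemic)
Conditions: Rh2(OAc)4 (2 mol %), ClCH2CH2Cl, 80 °C, slow addition of 7 (1.3 equiv)
Reagents that add atoms: none
Why: Rh2(OAc)4 turns the diazophosphonoacetate into an electrophilic rhodium carbenoid that inserts into the phenolic O–H bond of 8 (carbenoid O–H insertion, established for phenols with diazophosphonoacetates). No base is present, so the lactone is untouched, and the electron-poor C3'=C4' alkene is a poor partner for cyclopropanation.

Step 5
Reactants: 9 tert-butyl 2-(diethoxyphosphoryl)-2-[(6-methoxy-2-oxo-2H-chromen-7-yl)oxy]acetate; 10 formaldehyde (used as paraformaldehyde)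
Product: 11 tert-butyl 2-[(6-methoxy-2-oxo-2H-chromen-7-yl)oxy]prop-2-enoate
Conditions: (CH2O)n (3 equiv), K2CO3 (2 equiv), THF, 60 °C
Reagents that add atoms: none
Why: Horner–Wadsworth–Emmons olefination with formaldehyde, the standard conversion of an alpha-oxy-substituted phosphonoacetate into a 2-oxyacrylate; the C–H flanked by phosphonate, ester and aryloxy group is acidic enough for K2CO3, and the anhydrous medium spares the lactone. The stereocentre of 9 becomes sp2.

Step 6
Reactants: 11 tert-butyl 2-[(6-methoxy-2-oxo-2H-chromen-7-yl)oxy]prop-2-enoate
Product: 12 2-[(6-methoxy-2-oxo-2H-chromen-7-yl)oxy]prop-2-enoic acid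
Conditions: CF3CO2H, CH2Cl2, 0 °C to rt
Reagents that add atoms: none
Why: Acidolysis of the tert-butyl ester by alkyl–oxygen cleavage, the tert-butyl cation leaving as isobutene, frees the acid without hydroxide, which would open the lactone. The alkene bears an ester and an electron-poor aryloxy group on the same carbon, so it is a weak base and should not be protonated under these anhydrous conditions.

Step 7
Reactants: 12 2-[(6-methoxy-2-oxo-2H-chromen-7-yl)oxy]prop-2-enoic acid; 5 2-ethenyl-4-methoxy-5-[tri(propan-2-yl)silyloxy]phenol
Product: 13 2-ethenyl-4-methoxy-5-[tri(propan-2-yl)silyloxy]phenyl 2-[(6-methoxy-2-oxo-2H-chromen-7-yl)oxy]prop-2-enoate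
Conditions: DCC (1.2 equiv), DMAP (0.1 equiv), CH2Cl2, 0 °C to rt
Reagents that add atoms: none
Why: Steglich esterification; the carbodiimide activates 12 as the O-acylisourea and DMAP relays the acyl group to the only free hydroxyl of 5. The medium stays neutral to mildly basic, which the acid-sensitive vinylphenol and the silyl ether tolerate.

Step 8
Reactants: 13 2-ethenyl-4-methoxy-5-[tri(propan-2-yl)silyloxy]phenyl 2-[(6-methoxy-2-oxo-2H-chromen-7-yl)oxy]prop-2-enoate
Product: 14 6-methoxy-3-[(6-methoxy-2-oxo-2H-chromen-7-yl)oxy]-7-[tri(propan-2-yl)silyloxy]-2H-chromen-2-one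
Conditions: (H2IMes)Cl2Ru(=CH-C6H4-2-OiPr) (second-generation Hoveyda–Grubbs catalyst, 5–10 mol %), toluene (5 mM), 80 °C, argon sweep
Reagents that add atoms: none
Why: This is ring-closing olefin metathesis of the kind known for 2-vinylphenyl acrylates and methacrylates, which give coumarins. The catalyst should initiate at the accessible, electron-rich styrene terminus of 13 and give a ruthenium benzylidene that carries the ester tether. This adds across the 1,1-disubstituted CH2=C(OAr)CO2Ar alkene with ruthenium on the CH2 carbon, and cycloreversion of the ruthenacyclobutane releases 14 and Ru=CH2, whose methylidene leaves as ethene in the next turnover. The one ring formed, the unprimed pyranone, closes as a six-membered ring by metathesis between two terminal alkenes held ortho on one benzene ring. No stereocentre is formed, and the ring size allows only the cis ring alkene. Site selectivity is needed against the primed C3'=C4' alkene; this is an endocyclic, cis-disubstituted, electron-poor alkene of a conjugated pyranone whose ring opening would be uphill and reversible, so it should stay out. The connectivity cannot vary, because only the two terminal CH2 groups are exchanged, and the opposite orientation of the ruthenacycle is unproductive and would place a disubstituted aryloxy carbene on ruthenium. High dilution and removal of ethene guard against intermolecular metathesis at the styrene.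

Step 9
Reactants: 14 6-methoxy-3-[(6-methoxy-2-oxo-2H-chromen-7-yl)oxy]-7-[tri(propan-2-yl)silyloxy]-2H-chromen-2-one
Product: 15 7-hydroxy-6-methoxy-3-[(6-methoxy-2-oxo-2H-chromen-7-yl)oxy]-2H-chromen-2-one
Conditions: Bu4NF (1.1 equiv), AcOH (1.1 equiv), THF, 0 °C
Reagents that add atoms: none
Why: Fluoride attacks silicon and releases the phenol (silyl ether cleavage); the acetic acid buffer keeps the medium from becoming basic enough to open either lactone. No other group in 14 responds to fluoride.

## Compound list

1 | 2,4-dihydroxy-5-methoxybenzaldehyde | COc1cc(C=O)c(O)cc1O | starting material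
2 | 2-hydroxy-5-methoxy-4-[tri(propan-2-yl)silyloxy]benzaldehyde | COc1cc(C=O)c(O)cc1O[Si](C(C)C)(C(C)C)C(C)C | intermediate
3 | methyltriphenylphosphonium bromide | C[P+](c1ccccc1)(c1ccccc1)c1ccccc1.[Br-] | starting material
4 | methylidenetriphenylphosphorane (not isolated) | C=P(c1ccccc1)(c1ccccc1)c1ccccc1 | intermediate
5 | 2-ethenyl-4-methoxy-5-[tri(propan-2-yl)silyloxy]phenol | C=Cc1cc(OC)c(O[Si](C(C)C)(C(C)C)C(C)C)cc1O | intermediate
6 | tert-butyl 2-(diethoxyphosphoryl)acetate | CCOP(=O)(OCC)CC(=O)OC(C)(C)C | starting material
7 | tert-butyl 2-diazo-2-(diethoxyphosphoryl)acetate | CCOP(=O)(OCC)C(=[N+]=[N-])C(=O)OC(C)(C)C | intermediate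
8 | scopoletin (7-hydroxy-6-methoxy-2H-chromen-2-one) | COc1cc2ccc(=O)oc2cc1O | starting material
9 | tert-butyl 2-(diethoxyphosphoryl)-2-[(6-methoxy-2-oxo-2H-chromen-7-yl)oxy]acetate (racemic) | CCOP(=O)(OCC)C(Oc1cc2oc(=O)ccc2cc1OC)C(=O)OC(C)(C)C | intermediate
10 | formaldehyde | C=O | starting material
11 | tert-butyl 2-[(6-methoxy-2-oxo-2H-chromen-7-yl)oxy]prop-2-enoate | C=C(Oc1cc2oc(=O)ccc2cc1OC)C(=O)OC(C)(C)C | intermediate
12 | 2-[(6-methoxy-2-oxo-2H-chromen-7-yl)oxy]prop-2-enoic acid | C=C(Oc1cc2oc(=O)ccc2cc1OC)C(=O)O | intermediate
13 | 2-ethenyl-4-methoxy-5-[tri(propan-2-yl)silyloxy]phenyl 2-[(6-methoxy-2-oxo-2H-chromen-7-yl)oxy]prop-2-enoate | C=Cc1cc(OC)c(O[Si](C(C)C)(C(C)C)C(C)C)cc1OC(=O)C(=C)Oc1cc2oc(=O)ccc2cc1OC | intermediate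
14 | 6-methoxy-3-[(6-methoxy-2-oxo-2H-chromen-7-yl)oxy]-7-[tri(propan-2-yl)silyloxy]-2H-chromen-2-one | COc1cc2cc(Oc3cc4oc(=O)ccc4cc3OC)c(=O)oc2cc1O[Si](C(C)C)(C(C)C)C(C)C | intermediate
15 | 7-hydroxy-6-methoxy-3-[(6-methoxy-2-oxo-2H-chromen-7-yl)oxy]-2H-chromen-2-one | COc1cc2cc(Oc3cc4oc(=O)ccc4cc3OC)c(=O)oc2cc1O | target

## Step count and least certain steps

Total: 9 steps. Longest linear sequence: 7 steps (6 to 7 to 9 to 11 to 12 to 13 to 14 to 15, steps 3 to 9). The vinylphenol branch (steps 1 and 2) joins at step 7.

Step 8 (key step). The ring closure may stall. The ruthenium benzylidene formed at the styrene has to engage a 1,1-disubstituted alkene that is hindered and carries a donor oxygen and an acceptor ester on the same carbon. Intermolecular styrene–styrene metathesis or thermal decay of the catalyst could then outrun cyclisation. The fallback closes the same C3=C4 bond by carbonyl olefination instead of metathesis, and it sets out from 9 and 2. Acid cleavage of the tert-butyl ester of 9 (CF3CO2H, CH2Cl2) would give 2-(diethoxyphosphoryl)-2-[(6-methoxy-2-oxochromen-7-yl)oxy]acetic acid F1. DCC/DMAP esterification of F1 with the free phenol of aldehyde 2 would give 2-formyl-4-methoxy-5-[tri(propan-2-yl)silyloxy]phenyl 2-(diethoxyphosphoryl)-2-[(6-methoxy-2-oxochromen-7-yl)oxy]acetate F2. LiCl and DBU in MeCN would then bring about an intramolecular Horner–Wadsworth–Emmons reaction onto the ortho formyl group, and the route is rejoined at 14.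

Step 4. The carbenoid may be diverted before the phenol traps it. Scopoletin is sparingly soluble in the solvents that suit the catalyst, and a slowly supplied phenol leaves room for carbene dimerisation, insertion into adventitious water, or attack on the electron-rich benzene ring. The fallback avoids carbenoid chemistry and sets out from 8. tert-Butyl 2,3-dibromopropanoate F3 (from tert-butyl acrylate and Br2) would be heated with 8 and K2CO3 in acetone. Dehydrobromination in the flask, conjugate addition of the phenoxide, substitution at the alpha carbon and beta-elimination of aryloxide form the 2-aryloxyacrylate, a sequence used for simple phenols. The route is rejoined at 11, and 6, 7, 9 and 10 are no longer needed.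

Step 2. Olefination may be sluggish, because the phenoxide formed first deactivates the formyl group. Long exposure to the basic medium can then cost the silyl group, and the electron-rich vinylphenol can oligomerise on work-up. The fallback is a Peterson olefination from 2. Me3SiCH2MgCl (2.5 equiv, THF, 0 °C) adds to the magnesium-chelated aldehyde to give 2-[1-hydroxy-2-(trimethylsilyl)ethyl]-4-methoxy-5-[tri(propan-2-yl)silyloxy]phenol F4. Elimination of the beta-hydroxysilane with KH or KOtBu in THF gives the vinyl group, and the route is rejoined at 5.

Step 6. The strong acid may protonate the enol ether alkene, which would lead to cleavage of the aryl vinyl ether on work-up, or the free acrylic acid may oligomerise on concentration. The fallback moves the acid treatment to the saturated phosphonate and sets out from 9. CF3CO2H in CH2Cl2 gives the acid F1 described under step 8. DCC/DMAP coupling of F1 with 5 gives 2-ethenyl-4-methoxy-5-[tri(propan-2-yl)silyloxy]phenyl 2-(diethoxyphosphoryl)-2-[(6-methoxy-2-oxochromen-7-yl)oxy]acetate F5. Horner–Wadsworth–Emmons olefination of F5 with formaldehyde 10 ((CH2O)n, K2CO3, THF) installs the methylene group, and the route is rejoined at 13 without passing through 11 and 12.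

## Further compounds

F1 | step 8 | 2-(diethoxyphosphoryl)-2-[(6-methoxy-2-oxochromen-7-yl)oxy]acetic acid | CCOP(=O)(OCC)C(Oc1cc2oc(=O)ccc2cc1OC)C(=O)O
F2 | step 8 | 2-formyl-4-methoxy-5-[tri(propan-2-yl)silyloxy]phenyl 2-(diethoxyphosphoryl)-2-[(6-methoxy-2-oxochromen-7-yl)oxy]acetate | CCOP(=O)(OCC)C(Oc1cc2oc(=O)ccc2cc1OC)C(=O)Oc1cc(O[Si](C(C)C)(C(C)C)C(C)C)c(OC)cc1C=O
F3 | step 4 | tert-butyl 2,3-dibromopropanoate | CC(C)(C)OC(=O)C(Br)CBr
F4 | step 2 | 2-[1-hydroxy-2-(trimethylsilyl)ethyl]-4-methoxy-5-[tri(propan-2-yl)silyloxy]phenol | C[Si](C)(C)CC(O)c1cc(OC)c(O[Si](C(C)C)(C(C)C)C(C)C)cc1O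
F5 | step 6 | 2-ethenyl-4-methoxy-5-[tri(propan-2-yl)silyloxy]phenyl 2-(diethoxyphosphoryl)-2-[(6-methoxy-2-oxochromen-7-yl)oxy]acetate | CCOP(=O)(OCC)C(Oc1cc2oc(=O)ccc2cc1OC)C(=O)Oc1cc(O[Si](C(C)C)(C(C)C)C(C)C)c(OC)cc1C=C
A1 | alternative 1 | 7-tert-butoxy-6-methoxy-3-[(6-methoxy-2-oxochromen-7-yl)oxy]chromen-2-one | COc1cc2cc(Oc3cc4oc(=O)ccc4cc3OC)c(=O)oc2cc1OC(C)(C)C
A2 | alternative 1 | pentacarbonyl[(1-tert-butoxyethenyl)(methoxy)methylidene]chromium | COC(=[Cr])C(=C)OC(C)(C)C.[C-]#[O+].[C-]#[O+].[C-]#[O+].[C-]#[O+].[C-]#[O+]
A3 | alternative 1 | methyl (E)-2-[(6-methoxy-2-oxochromen-7-yl)oxy]pent-2-en-4-ynoate | C#C/C=C(\C(=O)OC)Oc1cc2oc(=O)ccc2cc1OC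
A4 | alternative 2 | 6-methoxy-3-[(6-methoxy-2-oxo-3,4-dihydrochromen-7-yl)oxy]-2-oxochromen-7-yl acetate | COc1cc2c(cc1Oc1cc3cc(OC)c(OC(C)=O)cc3oc1=O)OC(=O)CC2
A5 | alternative 2 | 6-[(7-acetoxy-6-methoxy-2-oxochromen-3-yl)oxy]-5-methoxyindan-1-one | COc1cc2c(cc1Oc1cc3cc(OC)c(OC(C)=O)cc3oc1=O)C(=O)CC2
A6 | alternative 2 | trifluoroperacetic acid | OOC(=O)C(F)(F)F
A7 | alternative 3 | 7-(benzyloxy)-6-methoxy-3-[(6-methoxy-2-oxochromen-7-yl)oxy]chromen-2-one | COc1cc2cc(Oc3cc4oc(=O)ccc4cc3OC)c(=O)oc2cc1OCc1ccccc1
A8 | alternative 3 | 5-(benzyloxy)-4-methoxy-2-[(E)-2-[(6-methoxy-2-oxochromen-7-yl)oxy]ethenyl]phenol | COc1cc(/C=C/Oc2cc3oc(=O)ccc3cc2OC)c(O)cc1OCc1ccccc1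
A9 | alternative 3 | palladium diacetate, Pd(OAc)2 | CC(=O)[O-].CC(=O)[O-].[Pd+2]
A10 | alternative 3 | 1,4-benzoquinone | O=C1C=CC(=O)C=C1
A11 | alternative 3 | carbon monoxide | [C-]#[O+]
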